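## Analysis of the target

Moracin Q is a 2-arylbenzofuran. Ring A is the benzo ring (C3a, C4 to C7, C7a), ring B the furan (O1, C2, C3) and ring C the 3,5-dihydroxyphenyl group on C2. There is no stereocentre, so the problem is one of substitution pattern and chemoselectivity. Ring A is pentasubstituted, with hydrogen only on C7: C4 carries a CH2–C(=O)–CH(CH3)2 chain, C5 a methoxy group and C6 a free hydroxyl. The two ring A oxygens must be differentiated from each other and from the two phenols of ring C. C4 is meta to both strong donors of ring A (O1 through C7a, and the C6 oxygen), so it cannot be reached by electrophilic substitution or directed metalation of a finished benzofuran; the chain has to come in with the ring. Sensitive features are the three electron-rich phenols, the enolisable ketone whose CH2 is activated by both the arene and the carbonyl, the reducible C2=C3 bond, and the methyl ether that must survive unmasking of the phenols. The strategy rests on reading C4, C5 and C6 as a 2-methoxy-1,3-diketone (carbonyls at C4 and C6, methoxy at C5), extended beyond C4 by a CH2–carbonyl unit and tied through the C7 methylene to C7a, which is then the α-carbon of a 2-arylfuran whose β-carbon is C3a. Forming the C3a–C4 bond therefore creates ring A with all three substituents in place.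

## Retrosynthetic reasoning

The three phenols of 15 are masked as benzyl ethers, which leads to 14. The three O–benzyl bonds are cut because they can be removed together, under neutral conditions, as the last operation, so the polyphenol is exposed only once. The forward step must spare the C2=C3 bond, the ketone and the methyl ether.

In 14 the bond between the ketone carbon and the isopropyl carbon is cut, which leads to the N-methoxy-N-methylamide 12. The cut is made here because the ring-forming step needs the end of the C4 chain at the carboxylic oxidation level, so the isopropyl group can only be added afterwards. The amide is chosen because its chelated adduct 13 accepts one isopropyl nucleophile and then stops.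

Amide 12 is traced to methyl ester 11, and 11 to the free phenol 10. The C6 hydroxyl is benzylated at this point so that the two organometallic steps are not run on a free phenol. It also means one kind of protecting group is removed at the end.

The key disconnection cuts the C3a–C4 bond of 10 and undoes the dehydration and the enolisation, which opens ring A to the acyclic chain of 8 (by way of carbinol 9). This bond is chosen because its formation is an attack of the furan β-carbon on a carbonyl carbon. The three substituents on C4, C5 and C6 are then simply the substituents of the chain, and no oxidant is needed to reach the aromatic level. Any other cut through ring A, or a cut in ring B, would require a pentasubstituted benzene to be made first. The forward reaction has to make carbon–carbon bond formation by the furan faster than oxygen cyclisation onto the ester and faster than acid damage to the furan.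

Precursor 8 is cut between the C6 carbonyl carbon and the methoxy-bearing C5 (benzofuran numbering). This gives amide 4 as acyl donor and keto ester 5 as nucleophile through its dianion 6. The cut is placed here because C5 is exactly the carbon that 6 uses as its nucleophilic site, so one commercial piece brings C4, C5, the methoxy group and the ester chain. The amide 4 is preferred to the ester 3 as acyl donor because its adduct 7 holds until the quench. The new diketone is therefore never exposed to 6, and the less acidic CH2 of the amide is less prone to proton transfer.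

Amide 4 comes from ester 3, and 3 is cut at the bond between furan C5 and ring C to give 1 and 2. Direct arylation uses the only free α-position of 1, so no pre-functionalised furan is needed, and ring C arrives complete and benzyl-protected in 2.

## Alternatives that were turned down

Alternative 1: Ring A is prepared as a complete benzene and ring B is closed last, at C2=C3.
- Disconnection: the furan double bond of 6-(benzyloxy)-2-[3,5-bis(benzyloxy)phenyl]-5-methoxy-4-(3-methylbut-2-en-1-yl)-1-benzofuran A1. This goes back to the benzylic phosphonium bromide A2, whose neighbouring phenol oxygen (future O1) carries the 3,5-bis(benzyloxy)benzoyl group.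
- Forward key step: a mild amine base removes a benzylic proton of A2. The carbanionic carbon (future C3) adds to the adjacent ester carbonyl (future C2), and phosphorus leaves as its oxide, giving the C2=C3 bond of A1 (intramolecular Wittig reaction on an ester).
- For it: this closure is standard for 2-arylbenzofurans, runs under mild base and raises no regiochemical question. On precedent it is clearly stronger than the key step chosen here.
- Against it: everything difficult about ring A is pushed back into A2, a pentasubstituted benzene with a prenyl group wedged between the benzylic carbon and the methoxy group and three differently substituted oxygens. Making that arene needs a long linear sequence of protections, a regiocontrolled C-prenylation and a benzylic functionalisation. A1 also still needs anti-Markovnikov hydration of the prenyl group and oxidation to reach the isopropyl ketone.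
- Comparison: alternative 1 has a safe key step and a long approach to it. The chosen route forms ring A and places its three substituents in one operation from a chain made in three steps, at the price of an unprecedented closure.

Alternative 2: The ring that is formed is ring C.
- Disconnection: the C1'–C6' bond of the dihydroxyphenyl ring in 5-[6-(benzyloxy)-5-methoxy-4-{[2-(propan-2-yl)-1,3-dioxolan-2-yl]methyl}-1-benzofuran-2-yl]benzene-1,3-diol A3, leading to the 1-(benzofuran-2-yl)hexane-1,3,5-trione A4.
- Forward key step: aqueous hydroxide makes the terminal methyl carbon of A4 add to the ketone attached to C2 in a six-membered intramolecular aldol reaction. Dehydration and enolisation of the two remaining ketones give the free 1,3-diol ring of A3.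
- For it: base-mediated folding of 1-aryl-1,3,5-triketones is established chemistry, so the key step is better precedented than the chosen one. Ring C emerges unprotected, which saves two benzyl groups.
- Against it: the step builds the one part of the molecule that can be bought ready-made (compound 2 contains it). It presupposes a benzofuran with the complete, differentiated ring A, the C4 chain masked as a ketal and an acyl handle on C2, so the hard problem is only moved upstream. The side-chain ketone must be protected because it would take part in the aldol chemistry, and the electron-rich diol A3 must then be carried through ketal hydrolysis and debenzylation.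
- Comparison: safer in its key step, but much worse in step economy because the strategic bond construction is spent on the easy ring.

Alternative 3: Ring A is again grown onto a furan, but by a pericyclic route.
- Disconnection: the C5–C6 bond of 2-[3,5-bis(benzyloxy)phenyl]-5-methoxy-4-{[2-(propan-2-yl)-1,3-dioxolan-2-yl]methyl}-1-benzofuran-6-ol A5 is cut and C7 is traced back to a diazo carbon. This gives the 2-(diazoacetyl)furan A6, which carries a methoxy-substituted vinyl group on C3.
- Forward key step: irradiation of A6 causes loss of the diazo nitrogen with a Wolff shift of the furan carbon (future C7a) to the former diazo carbon (C7). The ketene carbon so created (C6) bonds to the methoxy-bearing vinyl carbon (C5) in a six-electron electrocyclisation, and tautomerisation gives the C6 phenol of A5.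
- For it: the regiochemistry of ring A is fixed by the pericyclic topology, and the conditions are neutral, with no acid near the furan. The reaction class has precedent in dienylketene benzannulations. A5 already has the side chain at the ketone oxidation level, so the endgame is only ketal hydrolysis and debenzylation. On these points it is as strong as or stronger than the chosen route.
- Against it: A6 is a 2,3,5-trisubstituted furan with three different substituents, one a diazoketone and one an acid-labile enol ether next to a ketal. Making it needs a 3-acylfuran, a methoxymethylenation of a hindered ketone and a diazo transfer, each on a sensitive intermediate, and the photochemical step scales poorly.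
- Comparison: the chosen strategy offers a precursor assembled in three steps from three commercial compounds, with no labile functionality beyond the furan. It pays with a less certain ring closure and four steps after it.

Key step: step 4

Assumption: the methoxy-bearing carbon of 8 is configurationally labile, and it and the carbinol carbon of 9 both end as aromatic carbons, so 8 and 9 are handled as mixtures of tautomers and stereoisomers; 1, 2 and 5 are taken as purchasable.

## Route

Step 1
Reactants: 1 methyl 2-(furan-2-yl)acetate; 2 1,3-bis(benzyloxy)-5-bromobenzene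
Product: 3 methyl 2-{5-[3,5-bis(benzyloxy)phenyl]furan-2-yl}acetate
Conditions: Pd(OAc)2 (2 mol %), KOAc (2 equiv), 1 (2 equiv), DMAc, 130 °C
Reagents that add atoms: none
Why: Direct C–H arylation of a 2-substituted furan by concerted metalation–deprotonation should go at C5, the only free α-position; potassium acetate is too weak a base to enolise the ester, so arylation of the CH2 group is not expected.

Step 2
Reactants: 3 methyl 2-{5-[3,5-bis(benzyloxy)phenyl]furan-2-yl}acetate
Product: 4 2-{5-[3,5-bis(benzyloxy)phenyl]furan-2-yl}-N-methoxy-N-methylacetamide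
Conditions: MeNH(OMe)·HCl (1.5 equiv), i-PrMgCl (3 equiv), THF, −20 → 0 °C
Reagents that add atoms: N,O-dimethylhydroxylamine hydrochloride, CNOC.Cl
Why: Aminolysis of the methyl ester by the chloromagnesium amide formed in the flask (Weinreb amide formation); the magnesium amide is a good nucleophile but a poor base, so the acidic CH2 group should be left alone and the amide should not react further at this temperature.

Step 3
Reactants: 5 methyl 4-methoxy-3-oxobutanoate; 4 2-{5-[3,5-bis(benzyloxy)phenyl]furan-2-yl}-N-methoxy-N-methylacetamide
Product: 8 methyl 6-{5-[3,5-bis(benzyloxy)phenyl]furan-2-yl}-4-methoxy-3,5-dioxohexanoate (racemic keto–enol mixture), via the lithium sodium dianion of the keto ester 6 (not isolated), via the tetrahedral amide adduct 7 (not isolated)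
Conditions: 5 (2 equiv), NaH, THF, 0 °C; n-BuLi, 0 °C; 4, −78 → 0 °C; 1 M HCl, 0 °C
Reagents that add atoms: none
Why: γ-Acylation of a β-keto ester dianion by an N-methoxy-N-methylamide: the carbanion made last, on the methoxy-bearing carbon, is the reactive site of 6, and the chelated adduct 7 keeps the new ketone masked until the quench, so neither over-addition nor deprotonation of the product by 6 should occur. The excess of 6 allows for some proton transfer from the CH2 group of 4.

Step 4
Reactants: 8 methyl 6-{5-[3,5-bis(benzyloxy)phenyl]furan-2-yl}-4-methoxy-3,5-dioxohexanoate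
Product: 10 methyl 2-{2-[3,5-bis(benzyloxy)phenyl]-6-hydroxy-5-methoxy-1-benzofuran-4-yl}acetate, via the tertiary carbinol 9 (not isolated)
Conditions: TsOH·H2O (0.2 equiv), toluene (0.02 M), reflux, Dean–Stark trap
Reagents that add atoms: none
Why: Proposed new method: the acid protonates the C4 carbonyl of 8 (benzofuran numbering; the ketone that is also part of the β-keto ester), and the furan β-carbon next to the chain, the future C3a, attacks it in an intramolecular Friedel–Crafts hydroxyalkylation, after which loss of the proton from C3a restores the furan and gives carbinol 9. Ionisation of the tertiary, furan-stabilised C4–OH and loss of the C5 proton give the C4=C5 bond, and enolisation of the C6 ketone towards C7 completes the benzene ring, so one molecule of water is lost and no oxidant is needed. The closest known reaction types are the Friedel–Crafts cyclisation of 4-(2-furyl)butanoic acids to 6,7-dihydrobenzofuran-4(5H)-ones, furan-terminated cationic cyclisations and the Bradsher-type cyclodehydration of aryl ketones; a ketone of a 2-alkoxy-1,3-diketone as electrophile for a furan β-carbon is the untested element. Ring A is closed in a six-membered mode, 6-exo-trig at the carbonyl, with the nucleophilic C2=C3 bond of the furan lying inside the new ring. The two stereocentres of 9 (C4 and C5) are not controlled and need not be, since both become aromatic carbons. The step needs chemoselectivity for C–C bond formation over attack of an enol oxygen on the ester and over acid-induced opening of the furan, and site selectivity among the carbonyl groups: the C6 carbonyl is one carbon from the furan and could only close a four-membered ring, the ester only an eight-membered one, so C4 is the single carbonyl that the single free nucleophilic carbon can reach without strain, while the anhydrous, base-free medium with continuous removal of water disfavours hydrolytic furan opening and Claisen-type folding, and aromatisation makes the closure irreversible.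

Step 5
Reactants: 10 methyl 2-{2-[3,5-bis(benzyloxy)phenyl]-6-hydroxy-5-methoxy-1-benzofuran-4-yl}acetate
Product: 11 methyl 2-{6-(benzyloxy)-2-[3,5-bis(benzyloxy)phenyl]-5-methoxy-1-benzofuran-4-yl}acetate
Conditions: BnBr (1.2 equiv), K2CO3, DMF, rt
Reagents that add atoms: benzyl bromide, BrCc1ccccc1
Why: Williamson ether synthesis on the only acidic OH group; carbonate does not deprotonate the arylacetate CH2, so C-benzylation is not expected, and the phenol is now masked for the two organometallic steps.

Step 6
Reactants: 11 methyl 2-{6-(benzyloxy)-2-[3,5-bis(benzyloxy)phenyl]-5-methoxy-1-benzofuran-4-yl}acetate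
Product: 12 2-{6-(benzyloxy)-2-[3,5-bis(benzyloxy)phenyl]-5-methoxy-1-benzofuran-4-yl}-N-methoxy-N-methylacetamide
Conditions: MeNH(OMe)·HCl (1.5 equiv), i-PrMgCl (3 equiv), THF, −20 → 0 °C
Reagents that add atoms: N,O-dimethylhydroxylamine hydrochloride, CNOC.Cl
Why: The same Weinreb amide formation as in step 2; the benzyl and methyl ethers and the benzofuran are inert to the chloromagnesium amide.

Step 7
Reactants: 12 2-{6-(benzyloxy)-2-[3,5-bis(benzyloxy)phenyl]-5-methoxy-1-benzofuran-4-yl}-N-methoxy-N-methylacetamide
Product: 14 1-{6-(benzyloxy)-2-[3,5-bis(benzyloxy)phenyl]-5-methoxy-1-benzofuran-4-yl}-3-methylbutan-2-one, via the magnesium-chelated tetrahedral adduct 13 (not isolated)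
Conditions: i-PrMgCl (2.5 equiv), THF, −20 → 0 °C; 1 M HCl, 0 °C
Reagents that add atoms: isopropylmagnesium chloride, CC(C)[Mg]Cl
Why: Weinreb ketone synthesis: 13 is a five-membered chelate that cannot collapse before work-up, so a single isopropyl group should be delivered and no tertiary alcohol should form.

Step 8
Reactants: 14 1-{6-(benzyloxy)-2-[3,5-bis(benzyloxy)phenyl]-5-methoxy-1-benzofuran-4-yl}-3-methylbutan-2-one
Product: 15 1-[2-(3,5-dihydroxyphenyl)-6-hydroxy-5-methoxy-1-benzofuran-4-yl]-3-methylbutan-2-one (moracin Q)
Conditions: H2 (1 atm), Pd/C (10 %), EtOAc–MeOH, rt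
Reagents that add atoms: none
Why: Hydrogenolysis of the three aryl benzyl ethers; the aryl methyl ether, the ketone (its carbonyl carbon is not benzylic) and the benzofuran C2=C3 bond should survive at one atmosphere if the reaction is stopped at complete debenzylation.

## Compound list

1 | methyl 2-(furan-2-yl)acetate | COC(=O)Cc1ccco1 | starting material
2 | 1,3-bis(benzyloxy)-5-bromobenzene | Brc1cc(OCc2ccccc2)cc(OCc2ccccc2)c1 | starting material
3 | methyl 2-{5-[3,5-bis(benzyloxy)phenyl]furan-2-yl}acetate | COC(=O)Cc1ccc(-c2cc(OCc3ccccc3)cc(OCc3ccccc3)c2)o1 | intermediate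
4 | 2-{5-[3,5-bis(benzyloxy)phenyl]furan-2-yl}-N-methoxy-N-methylacetamide | CON(C)C(=O)Cc1ccc(-c2cc(OCc3ccccc3)cc(OCc3ccccc3)c2)o1 | intermediate
5 | methyl 4-methoxy-3-oxobutanoate | COCC(=O)CC(=O)OC | starting material
6 | lithium sodium 1,4-dimethoxybuta-1,3-diene-1,3-bis(olate), the dianion of 5 (formed in the flask) | COC([O-])=CC([O-])=COC.[Li+].[Na+] | intermediate
7 | lithium sodium salt of methyl 6-{5-[3,5-bis(benzyloxy)phenyl]furan-2-yl}-5-hydroxy-4-methoxy-5-[methoxy(methyl)amino]-3-oxohexanoate, enolate and alkoxide (formed in the flask, stereoisomer mixture) | COC(=O)C=C([O-])C(OC)C([O-])(Cc1ccc(-c2cc(OCc3ccccc3)cc(OCc3ccccc3)c2)o1)N(C)OC.[Li+].[Na+] | intermediate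
8 | methyl 6-{5-[3,5-bis(benzyloxy)phenyl]furan-2-yl}-4-methoxy-3,5-dioxohexanoate (racemic, keto–enol mixture) | COC(=O)CC(=O)C(OC)C(=O)Cc1ccc(-c2cc(OCc3ccccc3)cc(OCc3ccccc3)c2)o1 | intermediate
9 | methyl 2-{2-[3,5-bis(benzyloxy)phenyl]-4-hydroxy-5-methoxy-6-oxo-4,5,6,7-tetrahydro-1-benzofuran-4-yl}acetate (formed in the flask, diastereomer mixture) | COC(=O)CC1(O)C(OC)C(=O)Cc2oc(-c3cc(OCc4ccccc4)cc(OCc4ccccc4)c3)cc21 | intermediate
10 | methyl 2-{2-[3,5-bis(benzyloxy)phenyl]-6-hydroxy-5-methoxy-1-benzofuran-4-yl}acetate | COC(=O)Cc1c(OC)c(O)cc2oc(-c3cc(OCc4ccccc4)cc(OCc4ccccc4)c3)cc12 | intermediate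
11 | methyl 2-{6-(benzyloxy)-2-[3,5-bis(benzyloxy)phenyl]-5-methoxy-1-benzofuran-4-yl}acetate | COC(=O)Cc1c(OC)c(OCc5ccccc5)cc2oc(-c3cc(OCc4ccccc4)cc(OCc4ccccc4)c3)cc12 | intermediate
12 | 2-{6-(benzyloxy)-2-[3,5-bis(benzyloxy)phenyl]-5-methoxy-1-benzofuran-4-yl}-N-methoxy-N-methylacetamide | CON(C)C(=O)Cc1c(OC)c(OCc5ccccc5)cc2oc(-c3cc(OCc4ccccc4)cc(OCc4ccccc4)c3)cc12 | intermediate
13 | chloromagnesium alkoxide of 1-{6-(benzyloxy)-2-[3,5-bis(benzyloxy)phenyl]-5-methoxy-1-benzofuran-4-yl}-2-[methoxy(methyl)amino]-3-methylbutan-2-ol (formed in the flask, racemic) | CON(C)C(O[Mg]Cl)(C(C)C)Cc1c(OC)c(OCc5ccccc5)cc2oc(-c3cc(OCc4ccccc4)cc(OCc4ccccc4)c3)cc12 | intermediate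
14 | 1-{6-(benzyloxy)-2-[3,5-bis(benzyloxy)phenyl]-5-methoxy-1-benzofuran-4-yl}-3-methylbutan-2-one | CC(C)C(=O)Cc1c(OC)c(OCc5ccccc5)cc2oc(-c3cc(OCc4ccccc4)cc(OCc4ccccc4)c3)cc12 | intermediate
15 | 1-[2-(3,5-dihydroxyphenyl)-6-hydroxy-5-methoxy-1-benzofuran-4-yl]-3-methylbutan-2-one (moracin Q) | COc1c(O)cc2oc(-c3cc(O)cc(O)c3)cc2c1CC(=O)C(C)C | target

## Step count and least certain steps

Total: 8 steps. Longest linear sequence: 8 steps (1 to 15; 2 enters in step 1 and 5 in step 3).

**Step 4 (key step, proposed new method).**
- What may go wrong: cyclisation through oxygen instead of carbon, with an enol oxygen of the diketone closing onto the methyl ester and methanol lost; or acid-induced opening and oligomerisation of the furan. The diketone is largely enolised, which lowers the electrophilicity of C4, and the β-position is the less nucleophilic position of a furan.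
- Fallback (known chemistry, from 4 back to 10): ring A is closed by a Friedel–Crafts acylation and the C4 chain is added afterwards.
  - Amide 4 is acylated with the lithium enolate of methyl methoxyacetate (LiN(i-Pr)2, THF, −78 °C) to give methyl 4-{5-[3,5-bis(benzyloxy)phenyl]furan-2-yl}-2-methoxy-3-oxobutanoate F1.
  - The ketone is masked (1,2-bis(trimethylsilyloxy)ethane, Me3SiOTf cat., CH2Cl2, −78 °C) as methyl 2-[2-({5-[3,5-bis(benzyloxy)phenyl]furan-2-yl}methyl)-1,3-dioxolan-2-yl]-2-methoxyacetate F2.
  - LiOH in aqueous THF gives 2-[2-({5-[3,5-bis(benzyloxy)phenyl]furan-2-yl}methyl)-1,3-dioxolan-2-yl]-2-methoxyacetic acid F3.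
  - Trifluoroacetic anhydride in CH2Cl2 at 0 °C acylates the furan β-carbon intramolecularly, the known cyclisation type of 4-(2-furyl)butanoic acids, to give 2'-[3,5-bis(benzyloxy)phenyl]-5'-methoxy-5',7'-dihydro-4'H-spiro[1,3-dioxolane-2,6'-[1]benzofuran]-4'-one F4.
  - The lithium enolate of methyl acetate (THF, −78 °C) adds to the C4 ketone to give methyl 2-{2'-[3,5-bis(benzyloxy)phenyl]-4'-hydroxy-5'-methoxy-5',7'-dihydro-4'H-spiro[1,3-dioxolane-2,6'-[1]benzofuran]-4'-yl}acetate F5, the ethylene ketal of carbinol 9.
  - TsOH in wet acetone removes the ketal, and the liberated 9 should dehydrate and enolise to 10.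

**Step 3.**
- What may go wrong: proton transfer from the doubly activated CH2 group of 4 to dianion 6 in place of acylation, so that 4 is returned as its enolate and conversion stays low.
- Fallback (from 3 and 5 back to 8): a base-free acylation.
  - Ester 3 is saponified (LiOH) to 2-{5-[3,5-bis(benzyloxy)phenyl]furan-2-yl}acetic acid F6 and converted with oxalyl chloride into 2-{5-[3,5-bis(benzyloxy)phenyl]furan-2-yl}acetyl chloride F7.
  - Keto ester 5 is silylated twice, first to methyl 4-methoxy-3-[(trimethylsilyl)oxy]but-2-enoate F8 (Me3SiCl, NEt3), then to 1,4-dimethoxy-1,3-bis[(trimethylsilyl)oxy]buta-1,3-diene F9 (LiN(i-Pr)2, Me3SiCl, THF, −78 °C).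
  - F9 and F7 are combined in CH2Cl2 at −78 → 20 °C (Mukaiyama-type acylation at the terminal carbon of the diene), and aqueous acid work-up should give 8.

**Step 7.**
- What may go wrong: enolisation of the benzylic CH2 group of 12, or β-hydride transfer from the secondary Grignard reagent (reduction), in place of addition. The amide carbonyl is hindered by the 2,6-disubstituted arene next to it.
- Fallback (from 12 back to 14): i-Bu2AlH in THF at −78 °C reduces 12 to 2-{6-(benzyloxy)-2-[3,5-bis(benzyloxy)phenyl]-5-methoxy-1-benzofuran-4-yl}acetaldehyde F10. i-PrMgCl with CeCl3 at −78 °C adds to the much more electrophilic aldehyde to give racemic 1-{6-(benzyloxy)-2-[3,5-bis(benzyloxy)phenyl]-5-methoxy-1-benzofuran-4-yl}-3-methylbutan-2-ol F11. Dess–Martin periodinane oxidises F11 to 14.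

**Step 1.**
- What may go wrong: a second arylation at a furan β-position, arylation at the ester α-carbon, or slow turnover with this aryl bromide at the high temperature needed.
- Fallback (from 1 and 2 back to 3): a cross-coupling with both partners pre-functionalised. 1 is brominated at C5 (N-bromosuccinimide, DMF, 0 °C) to methyl 2-(5-bromofuran-2-yl)acetate F12. 2 is converted by Miyaura borylation (B2pin2, PdCl2(dppf), KOAc, dioxane, 80 °C) into 2-[3,5-bis(benzyloxy)phenyl]-4,4,5,5-tetramethyl-1,3,2-dioxaborolane F13. Suzuki coupling of F12 and F13 (Pd(PPh3)4, aqueous K2CO3, DME, 80 °C) should give 3.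

**Step 8.**
- What may go wrong: over-reduction of the C2=C3 bond of the benzofuran, or incomplete cleavage of the hindered C6 benzyl ether.
- Fallback (from 14 directly to 15): non-reductive debenzylation with BCl3 and pentamethylbenzene as cation scavenger in CH2Cl2 at −78 °C. This leaves the double bond and the ketone alone and, at this temperature, should not cleave the methyl ether.

## Further compounds

F1 | step 4 | methyl 4-{5-[3,5-bis(benzyloxy)phenyl]furan-2-yl}-2-methoxy-3-oxobutanoate (racemic) | COC(=O)C(OC)C(=O)Cc1ccc(-c2cc(OCc3ccccc3)cc(OCc3ccccc3)c2)o1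
F2 | step 4 | methyl 2-[2-({5-[3,5-bis(benzyloxy)phenyl]furan-2-yl}methyl)-1,3-dioxolan-2-yl]-2-methoxyacetate (racemic) | COC(=O)C(OC)C1(Cc2ccc(-c3cc(OCc4ccccc4)cc(OCc4ccccc4)c3)o2)OCCO1
F3 | step 4 | 2-[2-({5-[3,5-bis(benzyloxy)phenyl]furan-2-yl}methyl)-1,3-dioxolan-2-yl]-2-methoxyacetic acid (racemic) | OC(=O)C(OC)C1(Cc2ccc(-c3cc(OCc4ccccc4)cc(OCc4ccccc4)c3)o2)OCCO1
F4 | step 4 | 2'-[3,5-bis(benzyloxy)phenyl]-5'-methoxy-5',7'-dihydro-4'H-spiro[1,3-dioxolane-2,6'-[1]benzofuran]-4'-one (racemic) | COC1C(=O)c2cc(-c3cc(OCc4ccccc4)cc(OCc4ccccc4)c3)oc2CC12OCCO2
F5 | step 4 | methyl 2-{2'-[3,5-bis(benzyloxy)phenyl]-4'-hydroxy-5'-methoxy-5',7'-dihydro-4'H-spiro[1,3-dioxolane-2,6'-[1]benzofuran]-4'-yl}acetate (diastereomer mixture) | COC(=O)CC1(O)C(OC)C2(OCCO2)Cc2oc(-c3cc(OCc4ccccc4)cc(OCc4ccccc4)c3)cc21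
F6 | step 3 | 2-{5-[3,5-bis(benzyloxy)phenyl]furan-2-yl}acetic acid | OC(=O)Cc1ccc(-c2cc(OCc3ccccc3)cc(OCc3ccccc3)c2)o1
F7 | step 3 | 2-{5-[3,5-bis(benzyloxy)phenyl]furan-2-yl}acetyl chloride | ClC(=O)Cc1ccc(-c2cc(OCc3ccccc3)cc(OCc3ccccc3)c2)o1
F8 | step 3 | methyl 4-methoxy-3-[(trimethylsilyl)oxy]but-2-enoate | COCC(O[Si](C)(C)C)=CC(=O)OC
F9 | step 3 | 1,4-dimethoxy-1,3-bis[(trimethylsilyl)oxy]buta-1,3-diene | COC=C(O[Si](C)(C)C)C=C(OC)O[Si](C)(C)C
F10 | step 7 | 2-{6-(benzyloxy)-2-[3,5-bis(benzyloxy)phenyl]-5-methoxy-1-benzofuran-4-yl}acetaldehyde | O=CCc1c(OC)c(OCc5ccccc5)cc2oc(-c3cc(OCc4ccccc4)cc(OCc4ccccc4)c3)cc12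
F11 | step 7 | 1-{6-(benzyloxy)-2-[3,5-bis(benzyloxy)phenyl]-5-methoxy-1-benzofuran-4-yl}-3-methylbutan-2-ol (racemic) | CC(C)C(O)Cc1c(OC)c(OCc5ccccc5)cc2oc(-c3cc(OCc4ccccc4)cc(OCc4ccccc4)c3)cc12
F12 | step 1 | methyl 2-(5-bromofuran-2-yl)acetate | COC(=O)Cc1ccc(Br)o1
F13 | step 1 | 2-[3,5-bis(benzyloxy)phenyl]-4,4,5,5-tetramethyl-1,3,2-dioxaborolane | CC1(C)OB(c2cc(OCc3ccccc3)cc(OCc3ccccc3)c2)OC1(C)C
F0 | step 8 | none | none
A1 | alternative 1 | 6-(benzyloxy)-2-[3,5-bis(benzyloxy)phenyl]-5-methoxy-4-(3-methylbut-2-en-1-yl)-1-benzofuran | CC(C)=CCc1c(OC)c(OCc2ccccc2)cc2oc(-c3cc(OCc4ccccc4)cc(OCc4ccccc4)c3)cc12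
A2 | alternative 1 | {[4-(benzyloxy)-2-{[3,5-bis(benzyloxy)benzoyl]oxy}-5-methoxy-6-(3-methylbut-2-en-1-yl)phenyl]methyl}(triphenyl)phosphonium bromide | CC(C)=CCc1c(OC)c(OCc2ccccc2)cc(OC(=O)c2cc(OCc3ccccc3)cc(OCc3ccccc3)c2)c1C[P+](c1ccccc1)(c1ccccc1)c1ccccc1.[Br-]
A3 | alternative 2 | 5-[6-(benzyloxy)-5-methoxy-4-{[2-(propan-2-yl)-1,3-dioxolan-2-yl]methyl}-1-benzofuran-2-yl]benzene-1,3-diol | Oc1cc(O)cc(-c2cc3c(CC4(C(C)C)OCCO4)c(OC)c(OCc4ccccc4)cc3o2)c1
A4 | alternative 2 | 1-[6-(benzyloxy)-5-methoxy-4-{[2-(propan-2-yl)-1,3-dioxolan-2-yl]methyl}-1-benzofuran-2-yl]hexane-1,3,5-trione | CC(=O)CC(=O)CC(=O)c1cc2c(CC3(C(C)C)OCCO3)c(OC)c(OCc3ccccc3)cc2o1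
A5 | alternative 3 | 2-[3,5-bis(benzyloxy)phenyl]-5-methoxy-4-{[2-(propan-2-yl)-1,3-dioxolan-2-yl]methyl}-1-benzofuran-6-ol | COc1c(O)cc2oc(-c3cc(OCc4ccccc4)cc(OCc4ccccc4)c3)cc2c1CC1(C(C)C)OCCO1
A6 | alternative 3 | 1-{5-[3,5-bis(benzyloxy)phenyl]-3-{1-methoxy-3-[2-(propan-2-yl)-1,3-dioxolan-2-yl]prop-1-en-2-yl}furan-2-yl}-2-diazoethan-1-one (either alkene geometry) | [N-]=[N+]=CC(=O)c1oc(-c2cc(OCc3ccccc3)cc(OCc3ccccc3)c2)cc1C(=COC)CC1(C(C)C)OCCO1
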